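**Retrosynthetic overview**
1. Target 4 ⇒ plastoquinol-9 (3) by opening the O1–C2 bond of the pyran ring. This is the reverse of the tocopherol-cyclase cycloisomerisation, run on the unprotected quinol.
2. 3 ⇒ 2,3-dimethylhydroquinone (1) + all-E-solanesol (2) by cutting the aryl–C1' bond (aromatic prenylation).
3. Ring order: the benzene ring and all E-olefins are bought. The pyran ring is the only ring made, in the last step, and its closure sets the single stereocentre (2R) under catalyst control.

Assumption: commercial solanesol is the all-E isomer (≥95 %). The sense of induction of the chiral acid cannot be predicted with certainty, so step 2 uses whichever catalyst antipode gives 2R in the first analytical run (chiral HPLC against natural plastochromanol-8); both antipodes are equally accessible.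

**Step 1**
Reactants: 1 2,3-dimethylhydroquinone (3 equiv); 2 all-E-solanesol
Product: 3 plastoquinol-9, 2,3-dimethyl-5-[(2E,6E,10E,14E,18E,22E,26E,30E)-3,7,11,15,19,23,27,31,35-nonamethylhexatriaconta-2,6,10,14,18,22,26,30,34-nonaenyl]benzene-1,4-diol
Conditions: BF3·OEt2 (30 mol %), dioxane, 20 °C, Ar, dark, 24 h; degassed aq. NaHCO3 work-up; flash chromatography under Ar (degassed hexane/EtOAc), then recrystallisation (acetone, –20 °C)
Reagents that add atoms: none
Why: Dehydrative Friedel–Crafts allylation, in which BF3 ionises the allylic alcohol and the solanesyl cation is attacked at its primary terminus by one of the two equivalent free ring positions of the electron-rich hydroquinone, giving the linear 2'E product as a single regioisomer; excess 1 suppresses bis-allylation, dioxane tempers the acid so that chroman closure and polyene cyclisation stay minor, and no stereocentre is formed.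

**Step 2**
Reactants: 3 plastoquinol-9
Product: 4 (2R)-plastochromanol-8, (2R)-2,7,8-trimethyl-2-[(3E,7E,11E,15E,19E,23E,27E)-4,8,12,16,20,24,28,32-octamethyltritriaconta-3,7,11,15,19,23,27,31-octaenyl]-3,4-dihydro-2H-chromen-6-ol
Conditions: IDPi (confined BINOL-derived imidodiphosphorimidate Brønsted acid, 3,3'-aryl, N-triflyl; 5 mol %, the enantiomer that gives 2R), cyclohexane (0.02 M), 25 °C, Ar, dark, 48 h
Reagents that add atoms: none
Why: Proposed new method: the confined chiral acid hydrogen-bonds to the C4–OH next to the side chain and protonates C2' of the 2'E olefin while that phenolic oxygen closes on C3' in an asynchronous concerted Markovnikov 6-endo anti-addition (the tocopherol-cyclase mechanism), so the chiral anion pocket decides which face of C3' receives oxygen by telling the methyl group from the long chain and thereby sets 2R, and the eight remote olefins stay untouched because in an apolar non-fluorinated solvent they lack an internal nucleophile to assist protonation; the closest known reaction types are IDPi-catalysed enantioselective intramolecular hydroalkoxylation of unactivated alkenes and IDPi-catalysed protonative polyene cyclisation.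

**Compound list**
1 | 2,3-dimethylhydroquinone (2,3-dimethylbenzene-1,4-diol) | Cc1c(O)ccc(O)c1C | starting material
2 | all-E-solanesol | CC(C)=CCC/C(C)=C/CC/C(C)=C/CC/C(C)=C/CC/C(C)=C/CC/C(C)=C/CC/C(C)=C/CC/C(C)=C/CC/C(C)=C/CO | starting material
3 | plastoquinol-9 (2,3-dimethyl-5-all-E-solanesylbenzene-1,4-diol) | CC(C)=CCC/C(C)=C/CC/C(C)=C/CC/C(C)=C/CC/C(C)=C/CC/C(C)=C/CC/C(C)=C/CC/C(C)=C/CC/C(C)=C/Cc1cc(O)c(C)c(C)c1O | intermediate
4 | (2R)-plastochromanol-8 | CC(C)=CCC/C(C)=C/CC/C(C)=C/CC/C(C)=C/CC/C(C)=C/CC/C(C)=C/CC/C(C)=C/CC/C(C)=C/CC[C@]1(C)CCc2cc(O)c(C)c(C)c2O1 | target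

**Total step count:** 2
**Longest linear sequence:** 2

**Steps most likely to fail**

The route has only two steps, so both are ranked and there is no third step to rank.

Most likely to fail is step 2. The risks are that the catalyst discriminates only moderately between methyl and chain at C3', that a remote olefin is protonated, and that the para hydroxyl binds the catalyst. Any racemic chromanol carried over from step 1 would also lower the ee, so 3 must be free of it. Fallback: setting out from 3, the ring is closed without stereocontrol by p-TsOH·H2O (10 mol %) in toluene at 60 °C under Ar, a known reaction of polyprenyl quinols, to give racemic plastochromanol-8 F1. The enantiomers are then separated by preparative HPLC on a cellulose tris(3,5-dimethylphenylcarbamate) phase, the unwanted (2S)-plastochromanol-8 F2 is put aside, and the 2R fraction is compound 4, where the route is rejoined at its end. Here the stereocentre comes from resolution instead of asymmetric catalysis.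

Second is step 1. The yield of such BF3 condensations is modest (typically 20–35 %). The allyl cation also erodes the 2'E geometry somewhat, and the Z isomer, the bis-allylated quinol and racemic chromanol must all be removed. Fallback: setting out from 2, PBr3 (0.4 equiv) with a trace of pyridine in Et2O at –10 °C gives solanesyl bromide F3. Bu3SnLi in THF at –78 °C displaces bromide at the primary carbon to give tributyl(solanesyl)stannane F4. This allylstannane is coupled with 2,3-dimethyl-1,4-benzoquinone F5 (made from 1 with Ag2O in Et2O) under BF3·OEt2 in CH2Cl2 at –78 °C, a quinone allylation that transfers the allyl group with retention of the 2'E geometry. Aqueous KF/Na2S2O4 work-up returns compound 3, where the route is rejoined. This replaces the cationic Friedel–Crafts step by a stereoretentive allylmetal–quinone coupling, at the cost of two extra steps.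

**Further compounds**
F1 | step 2 | racemic plastochromanol-8 | CC(C)=CCC/C(C)=C/CC/C(C)=C/CC/C(C)=C/CC/C(C)=C/CC/C(C)=C/CC/C(C)=C/CC/C(C)=C/CCC1(C)CCc2cc(O)c(C)c(C)c2O1
F2 | step 2 | (2S)-plastochromanol-8 | CC(C)=CCC/C(C)=C/CC/C(C)=C/CC/C(C)=C/CC/C(C)=C/CC/C(C)=C/CC/C(C)=C/CC/C(C)=C/CC[C@@]1(C)CCc2cc(O)c(C)c(C)c2O1
F3 | step 1 | all-E-solanesyl bromide | CC(C)=CCC/C(C)=C/CC/C(C)=C/CC/C(C)=C/CC/C(C)=C/CC/C(C)=C/CC/C(C)=C/CC/C(C)=C/CC/C(C)=C/CBr
F4 | step 1 | tributyl(all-E-solanesyl)stannane | CC(C)=CCC/C(C)=C/CC/C(C)=C/CC/C(C)=C/CC/C(C)=C/CC/C(C)=C/CC/C(C)=C/CC/C(C)=C/CC/C(C)=C/C[Sn](CCCC)(CCCC)CCCC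
F5 | step 1 | 2,3-dimethyl-1,4-benzoquinone | CC1=C(C)C(=O)C=CC1=O
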